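**Retrosynthetic overview**

1. Numbering (3,7-dioxabicyclo[3.3.0]octane): C1 carbinol, C2 aryl, O3, C4, C5 (H), C6 aryl, O7, C8. Ring A = C1-C2-O3-C4-C5, ring B = C1-C5-C6-O7-C8.
2. The aryl–C2 and O3–C4 bonds are cut together. This opens ring A and gives the monocyclic ring B aldehyde 11 (C2 = CHO, C4 = CH2OTs, C1–O as SEM ether) and the aryl Grignard reagent 12.
3. Enabling feature: C2 lies between O3 and the oxygen-bearing quaternary C1. It is therefore the carbonyl carbon of an α-alkoxy aldehyde that a five-membered magnesium chelate can lock, and the oxygen it gains in the addition is placed to close a five-membered ring onto the primary C4. The trans C1/C5 relationship is stored without strain as two trans substituents on ring B.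
4. C1 comes from vinyl addition to ring B ketone 7, anti to the C4 arm. Ring B comes from a stereoconvergent radical cyclisation (Cp2TiCl) of epoxy propargyl ether 4. C6 comes from a Sharpless kinetic resolution.
5. Ring order: ring B (step 4), then the strained ring A (step 11).

Key step: step 11

Remark: read literally, the SMILES is (1S,2R,5S,6R) with the C1 hydroxyl and the C5 hydrogen on opposite faces, a trans-fused bicycle; the route is built for this strained diastereomer, so acid is avoided once ring A exists.

**Step 1**
Reactants: 1 3,4-dimethoxybenzaldehyde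
Product: 2 rac-1-(3,4-dimethoxyphenyl)prop-2-en-1-ol
Conditions: vinylMgBr, THF, 0 °C; then H2O
Reagents that add atoms: vinylmagnesium bromide, C=C[Mg]Br
Why: Grignard 1,2-addition to an aromatic aldehyde; the carbinol centre forms racemic and is resolved in step 2.

**Step 2**
Reactants: 2 rac-1-(3,4-dimethoxyphenyl)prop-2-en-1-ol
Product: 3 (S)-(3,4-dimethoxyphenyl)[(2R)-oxiran-2-yl]methanol (anti epoxy alcohol)
Conditions: Ti(OiPr)4 (0.1 equiv), L-(+)-DIPT (0.12 equiv), t-BuOOH (0.45 equiv), 4 Å MS, CH2Cl2, −20 °C
Reagents that add atoms: tert-butyl hydroperoxide, CC(C)(C)OO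
Why: Sharpless kinetic resolution by asymmetric epoxidation; with L-(+)-DIPT the (R)-alcohol is the fast enantiomer and should give the anti (erythro) epoxy alcohol, which fixes the later C6, while the slow enantiomer of 2 stays unchanged and is separated.

**Step 3**
Reactants: 3 (S)-(3,4-dimethoxyphenyl)[(2R)-oxiran-2-yl]methanol
Product: 4 (2R)-2-[(S)-(3,4-dimethoxyphenyl)(prop-2-yn-1-yloxy)methyl]oxirane
Conditions: NaH, propargyl bromide, Bu4NI (cat.), THF, −20 → 0 °C
Reagents that add atoms: propargyl bromide, C#CCBr
Why: Williamson etherification with a reactive propargylic bromide, run cold so that alkylation outruns Payne rearrangement; no stereocentre is touched.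

**Step 4**
Reactants: 4 (2R)-2-[(S)-(3,4-dimethoxyphenyl)(prop-2-yn-1-yloxy)methyl]oxirane
Product: 5 [(2R,3S)-2-(3,4-dimethoxyphenyl)-4-methylidenetetrahydrofuran-3-yl]methanol (aryl and CH2OH trans)
Conditions: Cp2TiCl2 (2.2 equiv), Zn, THF, rt, slow addition to 4; then 1 M HCl, 0 °C
Reagents that add atoms: none
Why: Reductive epoxide opening by Cp2TiCl (trivalent titanium) gives the secondary β-titanoxy radical, which closes ring B by 5-exo-dig attack on the alkyne; the planar radical erases the epoxide configuration, and the aryl-bearing centre should place the CH2O arm trans to the aryl group in a chair-like transition state.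

**Step 5**
Reactants: 5 [(2R,3S)-2-(3,4-dimethoxyphenyl)-4-methylidenetetrahydrofuran-3-yl]methanol
Product: 6 tert-butyl{[(2R,3S)-2-(3,4-dimethoxyphenyl)-4-methylidenetetrahydrofuran-3-yl]methoxy}dimethylsilane
Conditions: TBSCl, imidazole, CH2Cl2, 0 °C → rt
Reagents that add atoms: tert-butyldimethylsilyl chloride, CC(C)(C)[Si](C)(C)Cl
Why: Standard silylation of the primary alcohol, needed because a free or sulfonylated β-oxygen would not survive the ketone stage.

**Step 6**
Reactants: 6 TBS ether of 5
Product: 7 (4S,5R)-4-{[(tert-butyldimethylsilyl)oxy]methyl}-5-(3,4-dimethoxyphenyl)dihydrofuran-3(2H)-one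
Conditions: OsO4 (cat.), NaIO4, 2,6-lutidine, dioxane/H2O, rt
Reagents that add atoms: OsO4, O=[Os](=O)(=O)=O; NaIO4 (terminal oxidant, source of the carbonyl oxygen), [Na+].[O-]I(=O)(=O)=O
Why: Lemieux–Johnson oxidation removes the exocyclic CH2 and leaves the ring B ketone; the adjacent centre already holds its more stable trans arrangement, so enolisation would not change it.

**Step 7**
Reactants: 7 ring B ketone
Product: 8 (3S,4S,5R)-4-{[(tert-butyldimethylsilyl)oxy]methyl}-5-(3,4-dimethoxyphenyl)-3-ethenyltetrahydrofuran-3-ol (OH cis to CH2OTBS)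
Conditions: vinylMgBr, LaCl3·2LiCl (1 equiv), THF, 0 °C; then H2O
Reagents that add atoms: vinylmagnesium bromide, C=C[Mg]Br
Why: Lanthanide-assisted Grignard 1,2-addition to an enolisable ketone; vinyl should attack the face opposite the adjacent CH2OTBS arm, which puts the new hydroxyl cis to that arm and so sets C1 with the trans C1/C5 relationship.

**Step 8**
Reactants: 8 tertiary vinyl carbinol
Product: 9 (2R,3S,4S)-3-{[(tert-butyldimethylsilyl)oxy]methyl}-2-(3,4-dimethoxyphenyl)-4-ethenyl-4-{[2-(trimethylsilyl)ethoxy]methoxy}tetrahydrofuran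
Conditions: SEMCl, i-Pr2NEt, Bu4NI (cat.), ClCH2CH2Cl, 50 °C
Reagents that add atoms: 2-(trimethylsilyl)ethoxymethyl chloride, C[Si](C)(C)CCOCCl
Why: Acetal-type protection of the tertiary alcohol under amine base; the SEM group supplies the chelating oxygen for step 11 and blocks oxetane closure and Grob fragmentation from a free C1 alkoxide.

**Step 9**
Reactants: 9 SEM ether
Product: 10 [(2R,3S,4S)-2-(3,4-dimethoxyphenyl)-4-ethenyl-4-{[2-(trimethylsilyl)ethoxy]methoxy}tetrahydrofuran-3-yl]methyl 4-methylbenzenesulfonate
Conditions: TsF, DBU (0.2 equiv), MeCN, rt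
Reagents that add atoms: p-toluenesulfonyl fluoride, Cc1ccc(cc1)S(=O)(=O)F
Why: DBU-catalysed interchange of a silyl ether for a sulfonate with a sulfonyl fluoride (sulfur–fluoride exchange), driven by Si–F bond formation; only the primary O–Si bond reacts, and the C–Si bond of the SEM group is inert at room temperature.

**Step 10**
Reactants: 10 vinyl tosylate
Product: 11 [(2R,3S,4S)-2-(3,4-dimethoxyphenyl)-4-formyl-4-{[2-(trimethylsilyl)ethoxy]methoxy}tetrahydrofuran-3-yl]methyl 4-methylbenzenesulfonate
Conditions: OsO4 (cat.), NaIO4, 2,6-lutidine, dioxane/H2O, rt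
Reagents that add atoms: OsO4, O=[Os](=O)(=O)=O; NaIO4 (terminal oxidant, source of the carbonyl oxygen), [Na+].[O-]I(=O)(=O)=O
Why: Lemieux–Johnson oxidation of the only alkene gives the aldehyde, whose α-carbon is quaternary and cannot epimerise; sulfonate, SEM acetal and veratryl ring tolerate the buffered medium.

**Step 11**
Reactants: 11 ring B aldehyde; 12 3,4-dimethoxyphenylmagnesium bromide (commercial 0.5 M solution in THF)
Product: 14 (1S,2R,5S,6R)-2,6-bis(3,4-dimethoxyphenyl)-1-{[2-(trimethylsilyl)ethoxy]methoxy}-3,7-dioxabicyclo[3.3.0]octane (trans-fused), via bromomagnesium alkoxide 13 (not isolated)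
Conditions: MgBr2·OEt2 (1.5 equiv), CH2Cl2 (0.02 M), −78 °C; 12 (1.2 equiv), −78 °C; then THF/DMPU, warm to 40 °C; then H2O
Reagents that add atoms: 3,4-dimethoxyphenylmagnesium bromide (12), COc1ccc([Mg]Br)cc1OC
Why: MgBr2 ties the aldehyde oxygen and the C1–O(SEM) oxygen of 11 into a five-membered Cram chelate, 12 adds its aryl carbon to the aldehyde carbon at −78 °C (the new aryl–C2 bond), and on warming in DMPU the alkoxide 13 displaces the primary sulfonate at C4, so one operation delivers the C–C bond, the C2 stereocentre, the O3–C4 bond and ring A. The closest known reaction types are the chelation-controlled Grignard addition to α-alkoxy aldehydes and the tandem carbonyl addition/intramolecular Williamson etherification that turns γ-halo or γ-sulfonyloxy carbonyl compounds into 2-substituted tetrahydrofurans. Ring A closes in the 5-exo-tet mode, and because the displacement is irreversible under basic conditions, the strain of the trans ring fusion is paid for kinetically and cannot be relieved by reopening. C2 is controlled by the chelate: one face is flanked by C8H2, the other by C5 and the cis-1,3 aryl group at C6, so the aryl group should enter from the C8 side, which gives (2R) with the aryl group cis to the C1 oxygen. The step needs chemoselectivity of 12 for the aldehyde over the sulfonate, secured by the temperature staging and the near-stoichiometric charge of 12, and it needs alkylation of the C2 oxygen only, secured by the SEM group on the C1 oxygen. C1, C5 and C6 are spectators, since no bond to them is made or broken.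

**Step 12**
Reactants: 14 SEM-protected trans-fused bicycle
Product: 15 (1S,2R,5S,6R)-2,6-bis(3,4-dimethoxyphenyl)-3,7-dioxabicyclo[3.3.0]octan-1-ol (target)
Conditions: TBAF (excess), DMPU, 4 Å MS, 80 °C; then H2O
Reagents that add atoms: none
Why: Fluoride attacks the silicon of the SEM group, and fragmentation with loss of ethene and formaldehyde frees the tertiary alcohol without acid, so the ionisable benzylic ethers of the strained bicycle and all four stereocentres stay untouched.

**Compound list**

1 | 3,4-dimethoxybenzaldehyde | COc1ccc(C=O)cc1OC | starting material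
2 | rac-1-(3,4-dimethoxyphenyl)prop-2-en-1-ol | COc1ccc(cc1OC)C(O)C=C | intermediate
3 | (S)-(3,4-dimethoxyphenyl)[(2R)-oxiran-2-yl]methanol | COc1ccc(cc1OC)[C@H](O)[C@H]2CO2 | intermediate
4 | (2R)-2-[(S)-(3,4-dimethoxyphenyl)(prop-2-yn-1-yloxy)methyl]oxirane | COc1ccc(cc1OC)[C@H](OCC#C)[C@H]2CO2 | intermediate
5 | [(2R,3S)-2-(3,4-dimethoxyphenyl)-4-methylidenetetrahydrofuran-3-yl]methanol | COc1ccc(cc1OC)[C@@H]2OCC(=C)[C@H]2CO | intermediate
6 | TBS ether of 5 | COc1ccc(cc1OC)[C@@H]2OCC(=C)[C@H]2CO[Si](C)(C)C(C)(C)C | intermediate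
7 | (4S,5R)-4-{[(tert-butyldimethylsilyl)oxy]methyl}-5-(3,4-dimethoxyphenyl)dihydrofuran-3(2H)-one | COc1ccc(cc1OC)[C@@H]2OCC(=O)[C@H]2CO[Si](C)(C)C(C)(C)C | intermediate
8 | (3S,4S,5R)-4-{[(tert-butyldimethylsilyl)oxy]methyl}-5-(3,4-dimethoxyphenyl)-3-ethenyltetrahydrofuran-3-ol | COc1ccc(cc1OC)[C@@H]2OC[C@](O)(C=C)[C@H]2CO[Si](C)(C)C(C)(C)C | intermediate
9 | SEM ether of 8, (2R,3S,4S) | COc1ccc(cc1OC)[C@@H]2OC[C@](OCOCC[Si](C)(C)C)(C=C)[C@H]2CO[Si](C)(C)C(C)(C)C | intermediate
10 | primary tosylate, (2R,3S,4S), vinyl and SEM ether retained | COc1ccc(cc1OC)[C@@H]2OC[C@](OCOCC[Si](C)(C)C)(C=C)[C@H]2COS(=O)(=O)c3ccc(C)cc3 | intermediate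
11 | ring B aldehyde, (2R,3S,4S), with CH2OTs and SEM ether | COc1ccc(cc1OC)[C@@H]2OC[C@](OCOCC[Si](C)(C)C)(C=O)[C@H]2COS(=O)(=O)c3ccc(C)cc3 | intermediate
12 | 3,4-dimethoxyphenylmagnesium bromide | COc1ccc([Mg]Br)cc1OC | starting material
13 | bromomagnesium alkoxide of the (R)-benzylic carbinol from 11 and 12 (not isolated) | COc1ccc(cc1OC)[C@@H]2OC[C@](OCOCC[Si](C)(C)C)([C@H](O[Mg]Br)c3ccc(OC)c(OC)c3)[C@H]2COS(=O)(=O)c4ccc(C)cc4 | intermediate
14 | (1S,2R,5S,6R)-2,6-bis(3,4-dimethoxyphenyl)-1-{[2-(trimethylsilyl)ethoxy]methoxy}-3,7-dioxabicyclo[3.3.0]octane | COc1ccc([C@H]2OC[C@H]3[C@H](c4ccc(OC)c(OC)c4)OC[C@]23OCOCC[Si](C)(C)C)cc1OC | intermediate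
15 | (1S,2R,5S,6R)-2,6-bis(3,4-dimethoxyphenyl)-3,7-dioxabicyclo[3.3.0]octan-1-ol | COc1ccc([C@H]2OC[C@H]3[C@H](c4ccc(OC)c(OC)c4)OC[C@]23O)cc1OC | target

Total step count: 12. Longest linear sequence: 12 steps (1 → 15).

**Steps most likely to fail**

**Step 11.** The weakly nucleophilic magnesium alkoxide may close the strained ring too slowly. Halide exchange, elimination at C4/C5 or intermolecular etherification could then take over, and chelation control may erode once THF enters the medium.

The fallback sets out from 9 and comes back at 14; it separates the two events and closes the ring by redox dehydration instead of alkoxide displacement. Lemieux–Johnson cleavage of the vinyl group of 9 (OsO4 cat., NaIO4, 2,6-lutidine) should give the silyl-protected aldehyde F1. Chelation-controlled addition of 12 at −78 °C (MgBr2·OEt2, CH2Cl2) with an aqueous quench gives the benzylic alcohol F2, whose C2 epimers can be separated at this stage. TBAF at room temperature frees the primary alcohol to give the diol F3. Mitsunobu cyclodehydration (PPh3, DIAD, THF) then activates the primary hydroxyl and lets the neutral benzylic hydroxyl close ring A to 14.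

**Step 7.** Facial selectivity may be poor, because the aryl group at C6 sits on the face that vinyl has to use. Enolisation followed by β-elimination of the silyloxy group is a second risk.

The fallback sets out from 5 and comes back at 8; it sets C1 by hydroxyl direction instead of steric approach control. VO(acac)2/t-BuOOH in CH2Cl2 should deliver oxygen to the alkene face cis to the CH2OH group and give the spiro-epoxy alcohol F4. TBSCl/imidazole gives its silyl ether F5. Excess dimethylsulfonium methylide (Me3SI, n-BuLi, THF) opens the epoxide at its CH2 carbon and eliminates dimethyl sulfide. The product is the one-carbon-homologated tertiary allylic alcohol 8, with the C1–O bond never broken.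

**Step 12.** Fragmentation of the hindered tertiary SEM acetal may be incomplete, or the strained skeleton may degrade on long heating with basic fluoride.

The fallback sets out from 8 and comes back at 15; it dispenses with protection of the C1 hydroxyl. Lemieux–Johnson cleavage of 8 gives the α-hydroxy aldehyde F6. An excess of 12 first deprotonates the tertiary hydroxyl, and the resulting magnesium alkoxide chelate directs the aryl addition to the diol F7. TBAF at room temperature gives the triol F8. Mitsunobu cyclodehydration (PPh3, DIAD, THF) works through the activated primary hydroxyl under neutral conditions, so no C1 alkoxide is present to fragment, and it closes ring A directly to 15.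

**Further compounds**

F1 | step 11 | (2R,3S,4S)-ring B aldehyde with CH2OTBS and SEM ether | COc1ccc(cc1OC)[C@@H]2OC[C@](OCOCC[Si](C)(C)C)(C=O)[C@H]2CO[Si](C)(C)C(C)(C)C
F2 | step 11 | (R)-benzylic alcohol from F1 and 12, CH2OTBS and SEM ether retained | COc1ccc(cc1OC)[C@@H]2OC[C@](OCOCC[Si](C)(C)C)([C@H](O)c3ccc(OC)c(OC)c3)[C@H]2CO[Si](C)(C)C(C)(C)C
F3 | step 11 | diol from F2 (free CH2OH and benzylic OH, SEM ether retained) | COc1ccc(cc1OC)[C@@H]2OC[C@](OCOCC[Si](C)(C)C)([C@H](O)c3ccc(OC)c(OC)c3)[C@H]2CO
F4 | step 7 | spiro-epoxy alcohol from 5, epoxide oxygen cis to CH2OH | COc1ccc(cc1OC)[C@@H]2OC[C@]3(CO3)[C@H]2CO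
F5 | step 7 | TBS ether of F4 | COc1ccc(cc1OC)[C@@H]2OC[C@]3(CO3)[C@H]2CO[Si](C)(C)C(C)(C)C
F6 | step 12 | α-hydroxy aldehyde from 8 (free tertiary OH, CH2OTBS) | COc1ccc(cc1OC)[C@@H]2OC[C@](O)(C=O)[C@H]2CO[Si](C)(C)C(C)(C)C
F7 | step 12 | diol from F6 and 12 (tertiary OH, (R)-benzylic OH, CH2OTBS) | COc1ccc(cc1OC)[C@@H]2OC[C@](O)([C@H](O)c3ccc(OC)c(OC)c3)[C@H]2CO[Si](C)(C)C(C)(C)C
F8 | step 12 | triol from F7 | COc1ccc(cc1OC)[C@@H]2OC[C@](O)([C@H](O)c3ccc(OC)c(OC)c3)[C@H]2CO
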